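**Retrosynthetic overview**
- Target ⇒ cut the aryl ester C–O bond and the O-acetyl bond: fully built phenol + (2R,3S)-2,3-epoxybutanal (carbene redox O-acylation), acetyl from Ac2O.
- Epoxy aldehyde ⇒ crotonaldehyde + H2O2 (aminocatalytic epoxidation; the C3–O bond formed here is the (S) centre of the target).
- Phenol ⇒ Heck disconnection of the (E)-styrenyl tertiary allylic alcohol: ortho-iodophenol + 2-methylbut-3-en-2-ol.
- Iodophenol ⇒ methyl p-coumarate (ortho iodination).
- Rings: the benzene ring is bought and no ring of the target is built; the only ring made is the transient oxirane, opened again in the ester-forming step.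

Assumption: the facial sense of the epoxidation follows the usual shielding model for diarylprolinol silyl ethers (nucleophile enters the E,s-trans iminium anti to the CAr2OTMS group), so the (R)-catalyst is taken as the one that gives the (3S) C–O bond; both antipodes are catalogue items.

**Step 1**
Reactants: 1 methyl (E)-3-(4-hydroxyphenyl)acrylate (methyl p-coumarate)
Product: 2 methyl (E)-3-(4-hydroxy-3-iodophenyl)acrylate
Conditions: NIS (1.05 equiv), p-TsOH·H2O (10 mol%), MeCN, 0 °C to rt
Reagents that add atoms: N-iodosuccinimide, O=C1CCC(=O)N1I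
Why: Electrophilic aromatic substitution: acid-activated NIS iodinates the ring ortho to OH (para is blocked by the acrylate arm), the ester-deactivated cinnamate C=C is left alone, and 1.05 equiv keeps di-iodination low.

**Step 2**
Reactants: 2 methyl (E)-3-(4-hydroxy-3-iodophenyl)acrylate; 3 2-methylbut-3-en-2-ol
Product: 4 methyl (E)-3-[4-hydroxy-3-[(E)-3-hydroxy-3-methylbut-1-en-1-yl]phenyl]acrylate
Conditions: Pd(OAc)2 (5 mol%), n-Bu4NCl (1 equiv), NaHCO3 (2.5 equiv), 3 (3 equiv), DMF, 70 °C, N2; neutral work-up
Reagents that add atoms: none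
Why: Mizoroki–Heck reaction (ligand-free Jeffery conditions): ArPd adds to the terminal CH2 of 3 and, because the carbinol carbon carries no hydrogen, syn β-hydride elimination can only give the conjugated (E)-styrenyl tertiary allylic alcohol; the internal cinnamate alkene does not compete, and the mild base and neutral work-up keep the o-hydroxystyryl carbinol from cyclising to a 2,2-dimethylchromene.

**Step 3**
Reactants: 5 (E)-but-2-enal (crotonaldehyde)
Product: 6 (2R,3S)-3-methyloxirane-2-carbaldehyde
Conditions: (R)-2-[bis(3,5-bis(trifluoromethyl)phenyl)(trimethylsilyloxy)methyl]pyrrolidine (10 mol%), 35% aq H2O2 (1.3 equiv), CH2Cl2, rt, 4 h; then MnO2 (cat.), MgSO4, filter; used at once as a titrated CH2Cl2 solution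
Reagents that add atoms: hydrogen peroxide, OO
Why: Aminocatalytic Weitz–Scheffer-type epoxidation (iminium, then enamine): hydroperoxide adds to C3 of the E,s-trans iminium anti to the CAr2OTMS shield of the (R)-catalyst and the enamine closes on oxygen to give the trans epoxide, so the C3–O bond (the future acetoxy-bearing centre) is formed as (S); C2 stops being a stereocentre in step 4, so only the ee at C3 matters.

**Step 4**
Reactants: 4 methyl (E)-3-[4-hydroxy-3-[(E)-3-hydroxy-3-methylbut-1-en-1-yl]phenyl]acrylate; 6 (2R,3S)-3-methyloxirane-2-carbaldehyde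
Product: 8 methyl (E)-3-[4-[(S)-3-acetoxybutanoyl]oxy-3-[(E)-3-hydroxy-3-methylbut-1-en-1-yl]phenyl]acrylate (target CNP0325017.1), via aryl (S)-3-hydroxybutanoate 7 (not isolated)
Conditions: 6 (1.8 equiv), 3-benzyl-4,5-dimethylthiazolium chloride (20 mol%), i-Pr2NEt (20 mol%), CH2Cl2, 30 °C, 12 h; then pyridine (3 equiv), Ac2O (2 equiv), DMAP (5 mol%), 0 °C, 1 h; neutral work-up
Reagents that add atoms: acetic anhydride, CC(=O)OC(C)=O
Why: Proposed new method: carbene-catalysed internal-redox O-acylation of a phenol by an α,β-epoxy aldehyde with acetyl capture in the same flask. The thiazolylidene adds to the CHO of 6 and the Breslow intermediate opens the oxirane at C2–O (the internal oxidant), leaving the C3–O bond and its (S) configuration untouched. Tautomerisation gives the (S)-3-hydroxybutanoyl azolium, which the phenol(ate) of 4 (pKa about 9, a far better acyl acceptor than the tertiary alcohol) captures to form the aryl ester C–O bond and release the carbene. Ac2O/pyridine then acetylates only the secondary carbinol of 7. The closest known reaction type is carbene-catalysed redox esterification of epoxy aldehydes with simple aliphatic alcohols in excess (and phenol capture of acyl azoliums made from α-halo aldehydes); it has not been shown with a phenol as the limiting acyl acceptor on an epoxy aldehyde, nor coupled to O-acetylation.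

**Compound list**
1 | methyl (E)-3-(4-hydroxyphenyl)acrylate (methyl p-coumarate) | COC(=O)/C=C/c1ccc(O)cc1 | starting material
2 | methyl (E)-3-(4-hydroxy-3-iodophenyl)acrylate | COC(=O)/C=C/c1ccc(O)c(I)c1 | intermediate
3 | 2-methylbut-3-en-2-ol | C=CC(C)(C)O | starting material
4 | methyl (E)-3-[4-hydroxy-3-[(E)-3-hydroxy-3-methylbut-1-en-1-yl]phenyl]acrylate | COC(=O)/C=C/c1ccc(O)c(/C=C/C(C)(C)O)c1 | intermediate
5 | (E)-but-2-enal (crotonaldehyde) | C/C=C/C=O | starting material
6 | (2R,3S)-3-methyloxirane-2-carbaldehyde | O=C[C@@H]1O[C@H]1C | intermediate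
7 | methyl (E)-3-[4-[(S)-3-hydroxybutanoyl]oxy-3-[(E)-3-hydroxy-3-methylbut-1-en-1-yl]phenyl]acrylate | COC(=O)/C=C/c1ccc(OC(=O)C[C@H](C)O)c(/C=C/C(C)(C)O)c1 | intermediate (not isolated)
8 | methyl (E)-3-[4-[(S)-3-acetoxybutanoyl]oxy-3-[(E)-3-hydroxy-3-methylbut-1-en-1-yl]phenyl]acrylate | COC(=O)/C=C/c1ccc(OC(=O)C[C@H](C)OC(C)=O)c(/C=C/C(C)(C)O)c1 | target

**Step count and risks**
Total steps: 4. Longest linear sequence: 3 steps (1 → 2 → 4 → 8); the second branch (5 → 6) is one step and joins at step 4.

Steps most likely to fail:

Step 4 (the proposed new step). The acyl azolium may instead close to the β-lactone or oligomerise to 3-hydroxybutanoate chains. The ortho-substituted phenol may capture it slowly. 8 may lose AcOH by E1cB under pyridine/DMAP. The fallback is known chemistry and takes the stereocentre from the chiral pool instead of making it catalytically; it sets out from 4 and comes back at 8. Purchased ethyl (S)-3-hydroxybutanoate F1 is saponified (LiOH, THF/H2O, 0 °C) to (S)-3-hydroxybutanoic acid F2. F2 is acetylated (Ac2O, pyridine, aqueous work-up) to (S)-3-acetoxybutanoic acid F3. F3 is joined to 4 by Steglich esterification (DIC, 5 mol% DMAP, CH2Cl2, 0 °C) to give 8 directly.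

Step 3. The small, water-soluble, volatile epoxy aldehyde may be lost, the ee with the smallest enal may be short, or the assumed facial sense may be wrong. The sense is checked on 8 by chiral HPLC against material from the fallback above; the catalyst antipode is used if it is reversed. The fallback replaces aminocatalysis on the enal by metal-catalysed epoxidation of the allylic alcohol; it sets out from 5 and comes back at 6. Luche reduction (NaBH4, CeCl3·7H2O, MeOH, 0 °C) gives (E)-but-2-en-1-ol F4 (also a catalogue item). Sharpless asymmetric epoxidation with L-(+)-diisopropyl tartrate (Ti(Oi-Pr)4, t-BuOOH, 4 Å MS, CH2Cl2, −20 °C) gives (2S,3S)-(3-methyloxiran-2-yl)methanol F5 with a firmly established absolute sense. TEMPO/PhI(OAc)2 oxidation in CH2Cl2 returns 6 as a solution.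

Step 2. The free phenol may slow the palladium cycle, the tertiary allylic alcohol may dehydrate, or 4 may cyclise to the chromene on work-up. The fallback replaces the Heck reaction by cross-coupling with a preformed (E)-alkenylboron reagent; it sets out from 2 and comes back at 4. Purchased 2-methylbut-3-yn-2-ol F6 is converted by copper-catalysed formal hydroboration (B2pin2, CuCl/Xantphos, NaOt-Bu, MeOH, THF) into (E)-2-methyl-4-(4,4,5,5-tetramethyl-1,3,2-dioxaborolan-2-yl)but-3-en-2-ol F7. Suzuki–Miyaura coupling of F7 with 2 (Pd(dppf)Cl2, K3PO4, THF/H2O, 50 °C) gives 4 with the E geometry fixed by the boronate.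

**Further compounds**
F1 | step 4 | ethyl (S)-3-hydroxybutanoate (purchased) | CCOC(=O)C[C@H](C)O
F2 | step 4 | (S)-3-hydroxybutanoic acid | C[C@H](O)CC(=O)O
F3 | step 4 | (S)-3-acetoxybutanoic acid | CC(=O)O[C@@H](C)CC(=O)O
F4 | step 3 | (E)-but-2-en-1-ol | C/C=C/CO
F5 | step 3 | (2S,3S)-(3-methyloxiran-2-yl)methanol | OC[C@@H]1O[C@H]1C
F6 | step 2 | 2-methylbut-3-yn-2-ol (purchased) | C#CC(C)(C)O
F7 | step 2 | (E)-2-methyl-4-(4,4,5,5-tetramethyl-1,3,2-dioxaborolan-2-yl)but-3-en-2-ol | CC(C)(O)/C=C/B1OC(C)(C)C(C)(C)O1
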